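The ε-lactone (ring A, O–C3(=O)–C2=C1–C10–C5–C4) is made last. In the target C10 (quaternary, CH3) and C4 (O-bearing CMe2) stand 1,3 across C5–H of ring B, the pattern of a gem-dimethylcyclopropane fused to ring B; the lactone is therefore disconnected to that cyclopropane and propiolic acid. In the key step a photo-oxidant opens the C10–C4 σ bond as a radical cation, carboxylate binds C4 and the C10 radical closes on the alkyne: a formal (4+3) annulation that forms C1–C10 and O–C4, the Z-enoate and the C10 stereocentre at once. Its precursor is the finished bicyclo[2.2.2]octane core, built from (R)-carvone and a tetronic-acid-derived dienone by intramolecular Diels–Alder reaction.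

Key step: step 13

Remark on locants: ring B is C5–C6–C7–C8–C9–C10, C11 is the CH2 on C9 and C12 the CH2 on C8; the tetronic-acid-derived part keeps the 2-benzofuranone locants of compound 4 with primes (C1′ lactone C=O, C3′ OCH2, C3a′, C4′ quaternary C–CH3, C5′ ketone, C6′ C–CH3, C7′, C7a′); α is the ring-B face that carries H5 in the target.

Step 1
Reactants: 1 tetronic acid (furan-2,4(3H,5H)-dione); 2 2-methylpent-1-en-3-one
Product: 3 4-hydroxy-3-(2-methyl-3-oxopentyl)furan-2(5H)-one (racemic)
Conditions: Et3N (10 mol%), CH2Cl2, 25 °C
Reagents that add atoms: none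
Why: Amine-catalysed Michael addition of the vinylogous acid (C3 of tetronic acid) to the enone; the new CH(CH3) centre needs no control because it is planarised in step 10.

Step 2
Reactants: 3 4-hydroxy-3-(2-methyl-3-oxopentyl)furan-2(5H)-one
Product: 4 4,6-dimethyl-6,7-dihydro-2-benzofuran-1,5(3H,4H)-dione (racemic, C4/C6 diastereomers)
Conditions: p-TsOH·H2O (cat.), toluene, reflux, Dean–Stark
Reagents that add atoms: none
Why: Acid-catalysed intramolecular aldol-type condensation (Robinson-annulation logic) in which the enol of the ethyl ketone adds to C4 of the tetronic acid and water is lost, the only six-membered closure available; both stereocentres stay unassigned because C4 is deprotonated in step 9 and C6 dehydrogenated in step 10.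

Step 3
Reactants: 5 (R)-(−)-carvone
Product: 6 (5R,6S)-2,6-dimethyl-5-(prop-1-en-2-yl)cyclohex-2-en-1-one (trans-6-methylcarvone)
Conditions: LDA, THF, −78 °C; MeI, −78 to 0 °C
Reagents that add atoms: iodomethane CI
Why: Kinetic α′-enolate alkylation of the enone, methyl iodide entering trans to the isopropenyl group (this centre is re-formed in step 5).

Step 4
Reactants: 6 trans-6-methylcarvone
Product: 7 (5R,6S)-5-(2-bromopropan-2-yl)-2,6-dimethylcyclohex-2-en-1-one
Conditions: HBr (33% in AcOH), 0 °C
Reagents that add atoms: hydrogen bromide Br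
Why: Markovnikov hydrobromination of the electron-rich 1,1-disubstituted alkene at low temperature, which leaves the enone untouched as it does with carvone itself.

Step 5
Reactants: 7 tertiary bromide
Product: 8 (1S,6S)-1,3,7,7-tetramethylbicyclo[4.1.0]hept-3-en-2-one
Conditions: KOtBu, THF, 0 °C
Reagents that add atoms: none
Why: Intramolecular enolate alkylation (3-exo-tet, the classical carone ring closure) of the α′-dienolate on the tertiary bromide; a cyclopropane can only be cis-fused, so the carvone stereocentre fixes both ring-fusion carbons (future C5 and C10).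

Step 6
Reactants: 8 cyclopropyl enone
Product: 9 tosylhydrazone of 8
Conditions: TsNHNH2, EtOH, AcOH (cat.), 60 °C
Reagents that add atoms: 4-methylbenzenesulfonohydrazide Cc1ccc(cc1)S(=O)(=O)NN
Why: Acid-catalysed condensation of the ketone with tosylhydrazide.

Step 7
Reactants: 9 tosylhydrazone
Product: 10 1,3,7,7-tetramethylbicyclo[4.1.0]hept-2-ene (ring fusion as in 8)
Conditions: catecholborane, CHCl3, 0 °C; then NaOAc·3H2O, reflux
Reagents that add atoms: none
Why: Catecholborane reduction of an α,β-unsaturated tosylhydrazone: hydride adds to C=N, sulfinate leaves and the allylic diazene loses N2 by a retro-ene shift, which removes the oxygen and moves the double bond to C8=C9 (deoxygenative alkene transposition).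

Step 8
Reactants: 10 trisubstituted alkene
Product: 11 [1,7,7-trimethyl-3-methylidenebicyclo[4.1.0]heptan-2-yl]methanol (CH2OH on the face opposite the CMe2 bridge)
Conditions: paraformaldehyde, Me2AlCl, CH2Cl2, −78 to 0 °C
Reagents that add atoms: formaldehyde C=O
Why: Lewis-acid-promoted carbonyl-ene reaction: the C9–C11 bond forms at the less substituted alkene carbon with transfer of a methyl hydrogen (exocyclic C8=C12), and formaldehyde approaches the α face because the endo methyl of the gem-dimethylcyclopropane shields the other, which sets C9.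

Step 9
Reactants: 11 homoallylic alcohol; 4 4,6-dimethyl-6,7-dihydro-2-benzofuran-1,5(3H,4H)-dione
Product: 13 C4′-alkylated bicyclic dione (C4′ as in the SMILES; C6′ epimers), via primary triflate 12 (not isolated)
Conditions: Tf2O, 2,6-lutidine, CH2Cl2, −78 °C; then potassium enolate of 4 (KHMDS, THF/DMPU), −78 to 0 °C
Reagents that add atoms: none
Why: O-triflation, then SN2 C-alkylation of the doubly activated carbon acid C4′ (α to the ketone, vinylogous to the lactone) as its potassium enolate; no useful facial bias is expected at the new quaternary C4′, so 13 is separated from its C4′ epimer, which cannot attain the geometry of step 11.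

Step 10
Reactants: 13 C4′-alkylated dione
Product: 14 cyclohexa-2,4-dienone (6′,7′-didehydro-13)
Conditions: IBX, DMSO/fluorobenzene, 70 °C
Reagents that add atoms: none
Why: IBX dehydrogenation of the ketone through its only enol (C6′) gives the linearly conjugated 2,4-dienone and erases the C6′ centre.

Step 11
Reactants: 14 dienone
Product: 15 Diels–Alder adduct (bicyclo[2.2.2]octenone with C7′=C7a′ double bond)
Conditions: toluene, BHT (cat.), 130 °C, sealed tube
Reagents that add atoms: none
Why: Intramolecular Diels–Alder reaction of the 6,6-disubstituted cyclohexa-2,4-dienone (diene C3a′=C7a′–C7′=C6′) with the 1,1-disubstituted C8=C12 alkene (inverse electron demand), forming C8–C3a′ and C12–C6′; the one-carbon link C11 forces addition to the α face of C8, which gives the cis-fused cyclopentane and fixes C8, C3a′ and C6′ relative to C9 and C4′.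

Step 12
Reactants: 15 Diels–Alder adduct
Product: 16 saturated cyclopropane-bearing core (18 with the C10–C4 bond in place of the C1–C3/O unit)
Conditions: H2 (1 atm), Pd/C, EtOAc, 25 °C; then DBU, toluene, 60 °C
Reagents that add atoms: none
Why: Heterogeneous syn-hydrogenation of the α-alkylidene lactone alkene, then DBU equilibration of the enolisable lactone α-carbon C7a′ to the epimer expected to be more stable, with the lactone carbonyl over the ketone bridge and away from ring B (the natural configuration); the tetrasubstituted cyclopropane is inert.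

Step 13
Reactants: 16 cyclopropane-bearing core; 17 propiolic acid
Product: 18 andilesin C
Conditions: 17 (3 equiv), 9-mesityl-3,6-di-tert-butyl-10-phenylacridinium BF4 (5 mol%), 2,6-lutidine (20 mol%), (PhS)2 (10 mol%), 1,2-dichloroethane, 450 nm LEDs, 25 °C
Reagents that add atoms: none
Why: Proposed new method: single-electron oxidation of the tetraalkylcyclopropane by the excited acridinium gives a radical cation whose most substituted bond C10–C4 is the one-electron bond; propiolate attacks C4 from the rear (three-electron SN2) to form O–C4, and the released tertiary C10 radical adds 7-endo-dig to the β-carbon of the tethered ynoate to form C1–C10, the vinyl radical then being reduced by thiol hydrogen-atom transfer with turnover of the catalyst. The closest known reactions are the acridinium-mediated polar radical crossover cycloaddition of alkenes with unsaturated acids to γ-butyrolactones and the photoinduced-electron-transfer ring opening of alkylcyclopropanes by nucleophiles; replacing the alkene by a cyclopropane turns the (3+2) into a (4+3). The seven-membered lactone is closed by the radical 7-endo-dig step, which also fixes the Z-alkene because the vinyl radical is endocyclic. C5 is untouched, and the planar C10 radical is attacked on its α face because the axial C12 methylene on C8 blocks the β face, giving the trans A/B fusion with β-methyl. The step needs carboxylate attack at C4 and not at the neopentyl-like C10 (sterics), β- and not α-attack on the ynoate (a nucleophilic tertiary radical) and cyclisation before radical quenching (low thiol loading); no other group in 16 is oxidisable at this potential.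

Compound list
1 | tetronic acid (furan-2,4(3H,5H)-dione) | O=C1CC(=O)OC1 | starting material
2 | 2-methylpent-1-en-3-one | CCC(=O)C(C)=C | starting material
3 | 4-hydroxy-3-(2-methyl-3-oxopentyl)furan-2(5H)-one (racemic) | CCC(=O)C(C)CC1=C(O)COC1=O | intermediate
4 | 4,6-dimethyl-6,7-dihydro-2-benzofuran-1,5(3H,4H)-dione (racemic, diastereomers) | CC1CC2=C(COC2=O)C(C)C1=O | intermediate
5 | (R)-(−)-carvone | CC1=CC[C@H](CC1=O)C(C)=C | starting material
6 | (5R,6S)-2,6-dimethyl-5-(prop-1-en-2-yl)cyclohex-2-en-1-one | CC1=CC[C@H]([C@H](C)C1=O)C(C)=C | intermediate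
7 | (5R,6S)-5-(2-bromopropan-2-yl)-2,6-dimethylcyclohex-2-en-1-one | CC1=CC[C@H]([C@H](C)C1=O)C(C)(C)Br | intermediate
8 | (1S,6S)-1,3,7,7-tetramethylbicyclo[4.1.0]hept-3-en-2-one | CC1(C)[C@]2(C)[C@H]1CC=C(C)C2=O | intermediate
9 | tosylhydrazone of 8 | CC1(C)[C@]2(C)[C@H]1CC=C(C)C2=NNS(=O)(=O)c1ccc(C)cc1 | intermediate
10 | 1,3,7,7-tetramethylbicyclo[4.1.0]hept-2-ene (ring fusion as in 8) | CC1(C)[C@]2(C)[C@H]1CCC(C)=C2 | intermediate
11 | [1,7,7-trimethyl-3-methylidenebicyclo[4.1.0]heptan-2-yl]methanol, CH2OH anti to the CMe2 bridge | CC1(C)[C@]2(C)[C@H]1CCC(=C)[C@H]2CO | intermediate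
12 | trifluoromethanesulfonate of 11 | CC1(C)[C@]2(C)[C@H]1CCC(=C)[C@H]2COS(=O)(=O)C(F)(F)F | intermediate
13 | 4,6-dimethyl-4-{[1,7,7-trimethyl-3-methylidenebicyclo[4.1.0]heptan-2-yl]methyl}-6,7-dihydro-2-benzofuran-1,5(3H,4H)-dione (C4′ defined, C6′ epimers) | CC1(C)[C@]2(C)[C@H]1CCC(=C)[C@H]2C[C@@]3(C)C(=O)C(C)CC4=C3COC4=O | intermediate
14 | 6′,7′-didehydro-13 (cyclohexa-2,4-dienone) | CC1(C)[C@]2(C)[C@H]1CCC(=C)[C@H]2C[C@@]3(C)C(=O)C(C)=CC4=C3COC4=O | intermediate
15 | Diels–Alder adduct with C7′=C7a′ double bond | CC1(C)[C@]2(C)[C@H]1CC[C@@]13C[C@@]4(C)C=C5C(=O)OC[C@]51[C@@](C)(C[C@@H]23)C4=O | intermediate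
16 | saturated core with C10–C5–C4 gem-dimethylcyclopropane | CC1(C)[C@]2(C)[C@H]1CC[C@@]13C[C@@]4(C)C[C@@H]5C(=O)OC[C@]51[C@@](C)(C[C@@H]23)C4=O | intermediate
17 | propiolic acid | C#CC(=O)O | starting material
18 | andilesin C | CC1(C)OC(=O)C=C[C@@]2(C)[C@H]1CC[C@@]13C[C@@]4(C)C[C@@H]5C(=O)OC[C@]51[C@@](C)(C[C@@H]23)C4=O | target

Total steps: 13. Longest linear sequence: 11 steps (5 to 18, steps 3–13).

Steps most likely to fail

1. Step 13 (proposed new method). The C10 radical may be quenched by hydrogen transfer before it cyclises, or the carboxylate may open the radical cation at C10 instead of C4. The fallback uses known reactions, builds ring A early and carries it through; it sets out from 6 and comes back at 18. The lithium enolate of 6 (LDA) is vinylated by conjugate addition–elimination with tert-butyl (Z)-3-iodoacrylate, anti to the isopropenyl group, to give tert-butyl (Z)-3-[1,3-dimethyl-2-oxo-6-(prop-1-en-2-yl)cyclohex-3-en-1-yl]prop-2-enoate F1. Cobalt–salen/N-fluoropyridinium/silane hydroacyloxylation of the isopropenyl group (hydrogen-atom transfer, radical-polar crossover, loss of isobutene) closes the ε-lactone enone F2. F2 then follows steps 6–11: tosylhydrazone F3, transposed alkene F4, ene alcohol F5, triflate F6, alkylation of 4 to the C4′-alkylated dione F7, dienone F8 and Diels–Alder adduct F9. Chemoselective conjugate reduction of the α-alkylidene-γ-lactone of F9 with [(Ph3P)CuH]6, followed by DBU equilibration, gives 18.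

2. Step 9. The hindered primary triflate may be O-alkylated or not substituted at all by the fully substituted C4′ carbanion, and the new quaternary centre may form without facial selectivity. The fallback sets out from 12 (with 1) and comes back at 13. Tetronic acid 1 and 3-methylbut-3-en-2-one give the Michael adduct 4-hydroxy-3-(2-methyl-3-oxobutyl)furan-2(5H)-one F10, which is cyclised as in step 2 to 6-methyl-6,7-dihydro-2-benzofuran-1,5(3H,4H)-dione F11. The less hindered secondary C4′ of its potassium enolate is alkylated by 12 to the mono-alkylated dione F12. The small electrophile MeI then quaternises C4′ under a chiral quaternary-ammonium phase-transfer catalyst (catalyst-controlled face selection) to give 13.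

3. Step 11. Retro-ene fragmentation of the dienone to the phenol (aromatisation) may outrun the cycloaddition. The fallback sets out from 13 and comes back at 16. The C6′ silyl enol ether of 13 (TMSOTf, Et3N) is brominated with NBS to the tertiary α-bromo ketone F13. Bu3SnH/AIBN then generates the C6′ α-keto radical, which adds 7-endo to C12 of the exocyclic alkene; the resulting tertiary C8 radical adds 5-exo to C3a′ of the butenolide, and hydrogen transfer to the lactone α-radical gives 16 without dienone or hydrogenation.

Further compounds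
F1 | step 13 | tert-butyl (Z)-3-[1,3-dimethyl-2-oxo-6-(prop-1-en-2-yl)cyclohex-3-en-1-yl]prop-2-enoate (acrylate trans to isopropenyl) | CC1=CC[C@H]([C@](C)(/C=C\C(=O)OC(C)(C)C)C1=O)C(C)=C
F2 | step 13 | ε-lactone enone (lactone analogue of 8) | CC1(C)OC(=O)C=C[C@@]2(C)[C@H]1CC=C(C)C2=O
F3 | step 13 | tosylhydrazone of F2 | CC1(C)OC(=O)C=C[C@@]2(C)[C@H]1CC=C(C)C2=NNS(=O)(=O)c1ccc(C)cc1
F4 | step 13 | transposed alkene (lactone analogue of 10) | CC1(C)OC(=O)C=C[C@@]2(C)[C@H]1CCC(C)=C2
F5 | step 13 | ene alcohol (lactone analogue of 11) | CC1(C)OC(=O)C=C[C@@]2(C)[C@H]1CCC(=C)[C@H]2CO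
F6 | step 13 | triflate of F5 | CC1(C)OC(=O)C=C[C@@]2(C)[C@H]1CCC(=C)[C@H]2COS(=O)(=O)C(F)(F)F
F7 | step 13 | C4′-alkylated dione (lactone analogue of 13) | CC1(C)OC(=O)C=C[C@@]2(C)[C@H]1CCC(=C)[C@H]2C[C@@]3(C)C(=O)C(C)CC4=C3COC4=O
F8 | step 13 | dienone (lactone analogue of 14) | CC1(C)OC(=O)C=C[C@@]2(C)[C@H]1CCC(=C)[C@H]2C[C@@]3(C)C(=O)C(C)=CC4=C3COC4=O
F9 | step 13 | 7′,7a′-didehydro-andilesin C | CC1(C)OC(=O)C=C[C@@]2(C)[C@H]1CC[C@@]13C[C@@]4(C)C=C5C(=O)OC[C@]51[C@@](C)(C[C@@H]23)C4=O
F10 | step 9 | 4-hydroxy-3-(2-methyl-3-oxobutyl)furan-2(5H)-one (racemic) | CC(=O)C(C)CC1=C(O)COC1=O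
F11 | step 9 | 6-methyl-6,7-dihydro-2-benzofuran-1,5(3H,4H)-dione (racemic) | CC1CC2=C(COC2=O)CC1=O
F12 | step 9 | mono-alkylated dione (13 without the C4′ methyl) | CC1(C)[C@]2(C)[C@H]1CCC(=C)[C@H]2CC3C(=O)C(C)CC4=C3COC4=O
F13 | step 11 | 6′-bromo-13 | CC1(C)[C@]2(C)[C@H]1CCC(=C)[C@H]2C[C@@]3(C)C(=O)C(C)(Br)CC4=C3COC4=O
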